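Take one number first, the selectivity factor 0.723, the rate constant of Q + X over that of Z + X, read from the maple run below between 8.00 min and 20.0 min, so it carries the scatter of those readings.

| flask | Z | X | remark | time |
|---|---|---|---|---|
| maple | 0.70 M | 0.98 equiv | run made earlier |  |
| amber | 0.70 M | 0.800 equiv |  | 40 min |
| green | 0.70 M | 2.50 equiv |  | 40 min |
| teal | 0.70 M | 4.00 equiv |  | 40 min |

maple run (percent of the Z charged)

| time / min | Q / % | D / % | Z / % |
|---|---|---|---|
| 1.50 | 4.8 | 0.3 | 95.0 |
| 2.50 | 7.7 | 0.2 | 92.2 |
| 4.00 | 11.8 | 0.6 | 87.5 |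
| 8.00 | 20.0 | 2.3 | 78.2 |
| 12.0 | 26.1 | 3.6 | 70.6 |
| 20.0 | 33.2 | 6.7 | 59.9 |

(standard deviation of a reading: 0.3 percentage points)



- Q at the end, in percent of the Z charged, for each flask in turn (amber, green, teal)

Follow one X molecule to its fork: it strikes Z or Q with odds cZ against s·cQ. With these two steps, the fork number F = cZ/(s·cQ) says how many times faster Q is made than used, and cX cancels from it. Reckoned with this s, Q peaks where F is one, which lies at Z 31.0% with Q 42.9%.

Now place each flask. Maple's loss of Z up to 8.00 min, set against its mean X, gives 0.0358 /min per equivalent. Multiply by equivalents and time for the exposure N: 1.14 in amber, 3.58 in green, 5.72 in teal. The peak needs 1.17.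

Test that number. N holds X at its charge, yet reaching the peak takes 0.951 equiv of X, more than amber's 0.800 equiv. So N orders the flasks but gives no amounts. My reckoning: amber ends below 42.9% on the rising side, green past the peak, teal further past it.

The forecast gives 37%, 34% and 15%, with green “past the maximum”. The flasks give 37.1%, 33.5% and 14.4%.

    X + D → G + L (k = 0.00100 /M/min)
    X + Q → D + L (k = 0.0370 /M/min)
    Z + X → Q + L (k = 0.0520 /M/min)
    D ⇌ J (K = 1.10, k = 0.0140 /min)

In amber, Q is made, net, 5.00 times faster than it is used at 11.2 min and 1.99 times faster at 40.0 min, and F from the end state, Z 52.6% and Q 37.1%, comes to 1.96. In green, Z 10.6% and Q 33.5% put F at 0.438, below one, and Q has fallen from 42.7% at 20.0 min to 33.5% at 40.0 min.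

All runs are simulated for an exercise.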